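## Analysis of the target

Target 36 is a sesquineolignan built from a γ-butyrolactone (ring C: O1, C2 carbonyl, C3, C4, C5). C3 carries, through one CH2 group, C5' of a 2,3-trans-2-aryl-3-(hydroxymethyl)-7-methoxy-2,3-dihydrobenzofuran (rings A and B, primed locants). C4 carries a secondary benzylic carbinol carbon (C7) with a second guaiacyl ring (ring D). There are five stereocentres in two clusters: C3 (R) and C4 (R), trans on the lactone, with C7 (R) attached to C4; and C2' (S) and C3' (R), trans on the dihydrofuran. The CH2–aryl link insulates the clusters, so neither can relay its configuration to the other and each needs its own source of absolute configuration. The sensitive groups are the para-hydroxybenzylic alcohol at C7 and the para-hydroxybenzylic aryl ether at C2' (both ionise under acid to quinone methides), the lactone (under base the C7 hydroxyl can translactonise), and two free phenols. The difficulty lies in joining the halves at an unactivated CH2 group while three contiguous centres are controlled next to it, and in keeping the last steps near neutral. The strategy rests on one feature: C3 and C4 are adjacent ring carbons, each extended by one exocyclic carbon (the CH2 on C3, C7 on C4). The bonds C3–CH2 and C4–C7 can therefore be the two new bonds of a cyclobutane fused to a butenolide C3=C4, with the C7 oxygen on the four-membered ring as a tertiary cyclobutanol.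

## Retrosynthetic reasoning

36 is traced back to its tris-silyl ether 35 and then to ketone 34. Placing a carbonyl at C7 makes C4 epimerisable and lets the carbinol centre be set last, by reagent-controlled reduction of an aryl ketone. The forward steps are a face-selective hydride delivery and a buffered desilylation.

34 is the C4 epimer of 33. This operation is accepted because the cycloaddition used below can only deliver a cis relationship between the C3 and C4 substituents. C4–H is α to an aryl ketone, while C3–H is α only to the lactone, so base should move C4 alone, towards the more stable trans arrangement.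

In 33 the C5'–CH2 bond is cut, and in the same move the CH2 group is reconnected to C7. This gives cyclobutanol 12 and aryl bromide 32. The cut is made here because it is the only bond joining the two stereochemical clusters, so each half can be made separately. The forward reaction is a palladium-catalysed ring opening of the cyclobutanol alkoxide that cleaves the CH2–C7 bond, releases the C7 ketone and hands the CH2 group to the aryl partner. No thermal reaction places a one-carbon nucleophile on C3 and an aroyl group on C4 in one event.

12 comes from 11 by selective desilylation, and 11 comes from photoadduct 8 by removal of the auxiliary. The menthyloxy group is taken off at this stage, not after the union, for three reasons. Later it would sit β to an enolisable ketone and could be eliminated. C4 would have to be epimerised onto the face that the menthyloxy group occupies. A free C7 hydroxyl would compete in the relactonisation. The forward step is base-mediated opening of the acylal with hydride reduction in the same flask; a robust silyl ether on the cyclobutanol prevents retro-aldol opening.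

8 is cut at C3–CH2 and C4–C7, which gives furanone 4 and enol ether 7. This is the key disconnection: two skeletal bonds, one ring and the C3 stereocentre in one step, with C5 already at the lactone oxidation level. The forward reaction must be head-to-tail and must take place on the furanone face opposite the menthyloxy group.

4 is the menthyl acetal of lactol 2, which comes from 1 by photooxygenation; 3 supplies the chirality and is recovered in step 6. 7 is the silyl enol ether of ketone 6, made from 5.

32 is the bis-silyl ether of 31, and 31 is opened at O1'–C2' to diol 28 (through 29 and 30). This closure is stereoconvergent at C2' and thermodynamically trans, so only C3' has to be set beforehand.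

28 is cut between the aryl-bearing carbon and the carbinol carbon, which leads to aldol adduct 27 and from there to imide 22 and aldehyde 24. The auxiliary 20 fixes the future C3'. The carbinol configuration is irrelevant, which makes the aldol forgiving.

22 comes from acid 19, and 19 from phenol 13 by O-allylation, Claisen rearrangement to 15, protection to 16 and two-stage oxidative cleavage through 18. Bromine is present from the start, so its position is never in doubt. 24 is the methoxymethyl ether of 23.

## Alternatives that were turned down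

Alternative 1: The disconnection is O1'–C2' of the dihydrobenzofuran. In the forward key step, acid removes water from the benzylic carbinol of a 1,2-diarylpropane-1,3-diol (compound 29 of the route) and the ortho phenol adds to the quinone methide to give the trans bromide A1, which is identical with 31. In its favour, both carbinol epimers converge, the trans ring is the thermodynamic product, and one auxiliary-set centre controls two. Against it as the organising idea, it solves the easier cluster only. A1 is a fragment; the aryl–CH2 bond and the three contiguous centres of the lactone half are left without a plan. On the dihydrobenzofuran this closure is as good as anything available, and it is therefore kept as a supporting step (step 17). What the photocycloaddition strategy adds is the union and the lactone stereochemistry.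

Alternative 2: The disconnection is O1–C5 of the lactone, from a 3-substituted cyclobutanone A3. In the forward key step, a peracid under Sc(OTf)3 and a chiral N,N'-dioxide inserts oxygen next to one of the two diastereotopic CH2 groups to give lactone A2. In its favour, the step is catalytic, and C3 would then be set by trans-selective enolate alkylation of A2 with the benzylic bromide A7. That alkylation is classical and on this one bond probably more certain than the palladium step chosen here. Against it, the carbinol centre of A3 must be set separately, and the catalyst must then override the bias of that adjacent centre, in a branched oxygenated substrate rather than a 3-aryl one. A7 costs extra steps from A1 and is a labile electron-rich benzylic halide. A peracid meets an electron-rich arene. The length is comparable. The chosen strategy offers both substituent bonds in one step, absolute control from a recoverable auxiliary purified by crystallisation, and a C7 ketone that permits late reagent control.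

Alternative 3: The disconnection is C4–C5 and the O1–C2 acyl bond. In the forward key step, the ketone enolate of γ-keto ester A5 adds to formaldehyde A6 and the new alkoxide lactonises to give A4, which differs from 34 only in one silyl group. In its favour, it is the shortest route to the lactone and is stronger than the chosen route on step economy; the trans product is thermodynamic and the endgame would be the same. Against it, the one stereocentre of A5 (the future C3) has to be made first by a separate asymmetric alkylation and then sits α to an ester under enolate-forming base. Formaldehyde aldols are hard to hold at mono-addition and can dehydrate to the enone. The key step itself controls no absolute configuration. The chosen strategy sets C3 on a rigid bicycle before any enolisable ketone exists and brings C5 in with the butenolide.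

Key step: step 5

Assumption: the aryl-bearing cyclobutane carbon of 8, 11 and 12 is written as the aryl-exo epimer; this centre becomes the ketone carbon in step 19, so either epimer serves.

## Route

Step 1
Reactants: 1 furfural
Product: 2 5-hydroxy-2(5H)-furanone (racemic lactol)
Conditions: O2, rose bengal (cat.), hν (visible), MeOH, rt
Reagents that add atoms: oxygen, O=O
Why: Dye-sensitised singlet oxygen adds [4+2] across the furan; methanolysis of the endoperoxide expels the formyl carbon and leaves the pseudo-acid (photooxygenation of furfural).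

Step 2
Reactants: 2 5-hydroxy-2(5H)-furanone; 3 (+)-menthol, (1S,2R,5S)
Product: 4 (5S)-5-[(1S,2R,5S)-menthyloxy]-2(5H)-furanone
Conditions: camphorsulfonic acid (cat.), toluene, reflux (Dean–Stark); crystallisation from petroleum ether, mother liquor re-equilibrated with acid
Reagents that add atoms: none
Why: Acid-catalysed acetalisation of the lactol; the C5 epimers interconvert under acid and the (5S) epimer should be drained off by crystallisation, so C5 is set by crystallisation-driven equilibration.

Step 3
Reactants: 5 acetovanillone
Product: 6 1-[3-methoxy-4-(triisopropylsilyloxy)phenyl]ethanone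
Conditions: TIPSCl, imidazole, DMF, rt
Reagents that add atoms: triisopropylsilyl chloride, CC(C)[Si](Cl)(C(C)C)C(C)C
Why: Phenol silylation; TIPS is chosen because this aryl ether must later survive aqueous hydroxide (step 6) and HF·pyridine (step 7).

Step 4
Reactants: 6 1-[3-methoxy-4-(triisopropylsilyloxy)phenyl]ethanone
Product: 7 1-[3-methoxy-4-(triisopropylsilyloxy)phenyl]-1-(triethylsilyloxy)ethene
Conditions: TESOTf, Et3N, CH2Cl2, 0 °C
Reagents that add atoms: triethylsilyl triflate, CC[Si](CC)(CC)OS(=O)(=O)C(F)(F)F
Why: Soft enolisation of the aryl methyl ketone and O-silylation; TES replaces TMS so that the enol ether and the later tertiary silyl ether tolerate long irradiation, chromatography and the basic step 6.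

Step 5
Reactants: 4 (5S)-5-[(1S,2R,5S)-menthyloxy]-2(5H)-furanone; 7 1-[3-methoxy-4-(triisopropylsilyloxy)phenyl]-1-(triethylsilyloxy)ethene
Product: 8 (1R,4S,5R,6S)-6-[3-methoxy-4-(triisopropylsilyloxy)phenyl]-4-[(1S,2R,5S)-menthyloxy]-6-(triethylsilyloxy)-3-oxabicyclo[3.2.0]heptan-2-one (cis-fused; cyclobutane anti to menthyloxy; aryl exo)
Conditions: hν (medium-pressure Hg lamp, Pyrex filter), dry acetone, −20 °C; 7 (3 equiv) added in portions
Reagents that add atoms: none
Why: Acetone absorbs the light and passes its triplet energy to 4; the triplet furanone pairs with the electron-rich alkene 7, its alpha carbon bonds to the unsubstituted CH2 terminus, and the resulting 1,4-biradical (a secondary radical at the furanone beta carbon and a benzylic alpha-silyloxy radical) closes after spin inversion. The closest known reaction type is the enone–alkene [2+2] photocycloaddition of 5-alkoxy-2(5H)-furanones with ketene acetals and enol ethers, which places the donor-bearing carbon on the beta carbon (head-to-tail). The one ring formed, the cyclobutane, closes by radical–radical recombination within this biradical, and the fusion can only be cis because a trans-fused bicyclo[3.2.0] lactone is too strained. Lactone C3 (bicyclic C1) is set by the menthyloxy group on C5 of 4, which covers one face of the planar furanone so that the alkene adds anti to it; lactone C4 (bicyclic C5) follows from the cis fusion; the aryl-bearing carbon is not controlled and need not be. The step needs head-to-tail regioselectivity, which the strong polarisation of 7 should secure (nucleophilic CH2 terminus, radical-stabilising aryl/silyloxy carbon), and anti facial selectivity, which the auxiliary and the low temperature should secure. 7 has no stereogenic double bond, so triplet energy that leaks into it is lost as heat and costs irradiation time, not material. The TES ether lets 8 be freed from its facial isomer by chromatography and crystallisation, which matters because the diastereomeric purity of 8 becomes the enantiomeric purity of 11 once the auxiliary is gone.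

Step 6
Reactants: 8 photoadduct
Product: 11 (1R,5S,6S)-6-[3-methoxy-4-(triisopropylsilyloxy)phenyl]-6-(triethylsilyloxy)-3-oxabicyclo[3.2.0]heptan-2-one, via sodium formylcyclobutanecarboxylate 9 (not isolated), via sodium hydroxymethylcyclobutanecarboxylate 10 (not isolated)
Conditions: NaBH4, NaOH (1 M aq., 1.2 equiv), EtOH–THF, 0 °C; then 1 M HCl to pH 3, rt
Reagents that add atoms: sodium hydroxide, [Na+].[OH-] (one carboxyl oxygen passes through the carboxylate)
Why: Hydroxide opens the acylal lactone, the hemiacetal loses menthoxide, borohydride reduces the aldehyde as it forms, and acid relactonises the cis hydroxy acid (the known conversion of 5-alkoxybutyrolactones into butyrolactones by basic borohydride). The tertiary TES ether blocks retro-aldol opening of the cyclobutane, and only one hydroxyl is free, so only one lactone can form.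

Step 7
Reactants: 11 bicyclic lactone
Product: 12 (1R,5S,6S)-6-hydroxy-6-[3-methoxy-4-(triisopropylsilyloxy)phenyl]-3-oxabicyclo[3.2.0]heptan-2-one
Conditions: HF·pyridine, pyridine, THF, 0 °C → rt
Reagents that add atoms: none
Why: Buffered acidic fluoride cleaves the alkyl TES ether, while the aryl TIPS ether reacts much more slowly under these conditions; stronger acid is avoided because the tertiary benzylic carbinol ionises easily.

Step 8
Reactants: 13 4-bromo-2-methoxyphenol
Product: 14 1-(allyloxy)-4-bromo-2-methoxybenzene
Conditions: allyl bromide, K2CO3, acetone, reflux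
Reagents that add atoms: allyl bromide, C=CCBr
Why: Williamson O-alkylation of the phenoxide by SN2 at the allylic halide.

Step 9
Reactants: 14 1-(allyloxy)-4-bromo-2-methoxybenzene
Product: 15 2-allyl-4-bromo-6-methoxyphenol
Conditions: N,N-diethylaniline, 200 °C
Reagents that add atoms: none
Why: Aromatic Claisen rearrangement ([3,3] shift, then tautomerisation); only one ortho position is free and the para position is blocked by bromine.

Step 10
Reactants: 15 2-allyl-4-bromo-6-methoxyphenol
Product: 16 1-allyl-5-bromo-3-methoxy-2-(methoxymethoxy)benzene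
Conditions: MOMCl, iPr2NEt, CH2Cl2, 0 °C → rt
Reagents that add atoms: chloromethyl methyl ether, COCCl
Why: O-alkylation of the phenol; the MOM ether withstands the oxidations, the boron enolate and LiBH4, and is removed in the acid step 17.

Step 11
Reactants: 16 1-allyl-5-bromo-3-methoxy-2-(methoxymethoxy)benzene
Product: 18 2-[5-bromo-3-methoxy-2-(methoxymethoxy)phenyl]acetaldehyde, via vicinal diol 17 (not isolated)
Conditions: OsO4 (2 mol %), NaIO4, 2,6-lutidine, dioxane–H2O, rt
Reagents that add atoms: sodium periodate (oxygen source, relayed by OsO4), [Na+].[O-]I(=O)(=O)=O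
Why: Lemieux–Johnson cleavage: catalytic dihydroxylation of the terminal alkene and periodate cleavage of the diol; 2,6-lutidine suppresses over-oxidation.

Step 12
Reactants: 18 arylacetaldehyde
Product: 19 2-[5-bromo-3-methoxy-2-(methoxymethoxy)phenyl]acetic acid
Conditions: NaClO2, NaH2PO4, 2-methyl-2-butene, t-BuOH–H2O, rt
Reagents that add atoms: sodium chlorite, [Na+].[O-]Cl=O
Why: Pinnick oxidation; the alkene scavenges hypochlorite so that the electron-rich ring is not chlorinated.

Step 13
Reactants: 19 arylacetic acid; 20 (S)-4-benzyl-2-oxazolidinone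
Product: 22 (S)-4-benzyl-3-{2-[5-bromo-3-methoxy-2-(methoxymethoxy)phenyl]acetyl}oxazolidin-2-one, via mixed pivalic anhydride 21 (not isolated)
Conditions: PivCl, Et3N, THF, −20 °C; then 20, LiCl, rt
Reagents that add atoms: none
Why: The acid is activated as the mixed pivalic anhydride and N-acylates the oxazolidinone under LiCl/Et3N; attack occurs at the less hindered arylacetyl carbonyl.

Step 14
Reactants: 23 vanillin
Product: 24 3-methoxy-4-(methoxymethoxy)benzaldehyde
Conditions: MOMCl, iPr2NEt, CH2Cl2, 0 °C → rt
Reagents that add atoms: chloromethyl methyl ether, COCCl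
Why: Phenol protection with the same acid-labile group as on ring B, so that one acid treatment frees both phenols in step 17.

Step 15
Reactants: 22 imide; 24 3-methoxy-4-(methoxymethoxy)benzaldehyde
Product: 27 (S)-4-benzyl-3-{(2S,3S)-2-[5-bromo-3-methoxy-2-(methoxymethoxy)phenyl]-3-hydroxy-3-[3-methoxy-4-(methoxymethoxy)phenyl]propanoyl}oxazolidin-2-one, via boron enolate 25 (not isolated), via boron aldolate 26 (not isolated)
Conditions: Bu2BOTf, iPr2NEt, CH2Cl2, −78 → 0 °C; 24, −78 → 0 °C; pH 7 buffer, MeOH, H2O2, 0 °C
Reagents that add atoms: none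
Why: Evans syn-aldol reaction: the Z boron enolate reacts through a chair Zimmerman–Traxler transition state on the face away from the benzyl group of the auxiliary. This fixes the aryl-bearing carbon (the later C3'); the carbinol centre is formed syn but is erased in step 17.

Step 16
Reactants: 27 aldol adduct
Product: 28 (1S,2R)-2-[5-bromo-3-methoxy-2-(methoxymethoxy)phenyl]-1-[3-methoxy-4-(methoxymethoxy)phenyl]propane-1,3-diol
Conditions: LiBH4, THF–H2O (1 equiv), 0 °C
Reagents that add atoms: none
Why: LiBH4 reduces the exocyclic imide carbonyl and releases the auxiliary; the α-aryl stereocentre is not enolised under these hydride conditions.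

Step 17
Reactants: 28 bis-MOM diol
Product: 31 (2S,3R)-5-bromo-2-(4-hydroxy-3-methoxyphenyl)-3-(hydroxymethyl)-7-methoxy-2,3-dihydrobenzofuran, via free triol 29 (not isolated), via quinone methide 30 (not isolated)
Conditions: conc. HCl (cat.), MeOH–THF, 45 °C
Reagents that add atoms: none
Why: Acid removes both MOM ethers, the para-hydroxybenzylic carbinol of 29 loses water to the quinone methide 30 (or its O-protonated form), and the ortho phenol oxygen adds to the methide carbon in a 5-exo-trig closure. The addition is reversible, so both carbinol epimers converge on the trans ring and C2' is set by the fixed C3'.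

Step 18
Reactants: 31 dihydrobenzofuran bromide
Product: 32 (2S,3R)-5-bromo-3-[(tert-butyldimethylsilyloxy)methyl]-2-[4-(tert-butyldimethylsilyloxy)-3-methoxyphenyl]-7-methoxy-2,3-dihydrobenzofuran
Conditions: TBSCl, imidazole, DMF, rt
Reagents that add atoms: tert-butyldimethylsilyl chloride, CC(C)(C)[Si](C)(C)Cl
Why: Silylation of the phenol and the primary alcohol; both would interfere with the palladium alkoxide chemistry of step 19, and the TBS ethers leave together with the TIPS group at the end.

Step 19
Reactants: 12 cyclobutanol; 32 aryl bromide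
Product: 33 (3R,4S)-3-{[(2S,3R)-3-[(tert-butyldimethylsilyloxy)methyl]-2-[4-(tert-butyldimethylsilyloxy)-3-methoxyphenyl]-7-methoxy-2,3-dihydrobenzofuran-5-yl]methyl}-4-[3-methoxy-4-(triisopropylsilyloxy)benzoyl]dihydrofuran-2(3H)-one (3,4-cis)
Conditions: Pd(OAc)2 (5 mol %), XPhos (10 mol %), Cs2CO3, toluene, 80 °C
Reagents that add atoms: none
Why: Oxidative addition of 32 to zerovalent palladium, exchange of bromide for the cesium alkoxide of 12 and β-carbon elimination of the less substituted C–CH2 bond release the aryl ketone and a primary alkylpalladium, which reductively eliminates to the aryl–CH2 bond (palladium-catalysed ring-opening arylation of tert-cyclobutanols with aryl bromides). Chelation of the alkylpalladium by the lactone carbonyl and the bulky biaryl phosphine should favour reductive elimination over β-hydride elimination; C3 is not touched.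

Step 20
Reactants: 33 cis keto lactone
Product: 34 (3R,4R)-3-{[(2S,3R)-3-[(tert-butyldimethylsilyloxy)methyl]-2-[4-(tert-butyldimethylsilyloxy)-3-methoxyphenyl]-7-methoxy-2,3-dihydrobenzofuran-5-yl]methyl}-4-[3-methoxy-4-(triisopropylsilyloxy)benzoyl]dihydrofuran-2(3H)-one (3,4-trans)
Conditions: DBU (0.2 equiv), CH2Cl2, 0 °C → rt
Reagents that add atoms: none
Why: C4–H is α to the aryl ketone and is removed far more easily than C3–H; reprotonation under equilibrium gives the 3,4-trans lactone, the more stable arrangement of two vicinal carbon substituents. The ring oxygen β to the ketone is endocyclic and poorly aligned with the exocyclic enolate, so ring opening should be slow.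

Step 21
Reactants: 34 trans keto lactone
Product: 35 (3R,4R)-3-{[(2S,3R)-3-[(tert-butyldimethylsilyloxy)methyl]-2-[4-(tert-butyldimethylsilyloxy)-3-methoxyphenyl]-7-methoxy-2,3-dihydrobenzofuran-5-yl]methyl}-4-{(R)-hydroxy[3-methoxy-4-(triisopropylsilyloxy)phenyl]methyl}dihydrofuran-2(3H)-one
Conditions: (S)-2-methyl-CBS-oxazaborolidine (0.5 equiv), BH3·SMe2, THF, −20 °C; MeOH quench
Reagents that add atoms: none
Why: Corey–Bakshi–Shibata reduction: the ketone binds to the catalyst boron anti to the aryl group (the large substituent) and hydride is delivered to the face that gives the (R) carbinol, as for aryl alkyl ketones with the (S) catalyst. The lactone is not reduced by borane at this temperature.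

Step 22
Reactants: 35 tris-silyl ether
Product: 36 target, (3R,4R)-4-[(R)-hydroxy(4-hydroxy-3-methoxyphenyl)methyl]-3-{[(2S,3R)-2-(4-hydroxy-3-methoxyphenyl)-3-(hydroxymethyl)-7-methoxy-2,3-dihydrobenzofuran-5-yl]methyl}dihydrofuran-2(3H)-one
Conditions: TBAF, AcOH (1:1), THF, 0 °C → rt
Reagents that add atoms: none
Why: Fluoride cleaves the aryl TIPS, aryl TBS and primary TBS ethers; acetic acid buffers the phenoxides and alkoxides so that neither translactonisation through the C7 hydroxyl nor quinone-methide chemistry at C7 or C2' sets in.

## Compound list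

1 | furfural | O=Cc1ccco1 | starting material
2 | 5-hydroxy-2(5H)-furanone (racemic) | O=C1C=CC(O)O1 | intermediate
3 | (+)-menthol, (1S,2R,5S) | CC(C)[C@H]1CC[C@H](C)C[C@@H]1O | starting material
4 | (5S)-5-[(1S,2R,5S)-menthyloxy]-2(5H)-furanone | O=C1C=C[C@@H](O[C@H]2C[C@@H](C)CC[C@@H]2C(C)C)O1 | intermediate
5 | acetovanillone | CC(=O)c1ccc(O)c(OC)c1 | starting material
6 | 1-[3-methoxy-4-(triisopropylsilyloxy)phenyl]ethanone | CC(=O)c1ccc(O[Si](C(C)C)(C(C)C)C(C)C)c(OC)c1 | intermediate
7 | 1-[3-methoxy-4-(triisopropylsilyloxy)phenyl]-1-(triethylsilyloxy)ethene | C=C(O[Si](CC)(CC)CC)c1ccc(O[Si](C(C)C)(C(C)C)C(C)C)c(OC)c1 | intermediate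
8 | (1R,4S,5R,6S)-6-aryl-4-[(1S,2R,5S)-menthyloxy]-6-(triethylsilyloxy)-3-oxabicyclo[3.2.0]heptan-2-one, aryl = 3-methoxy-4-(triisopropylsilyloxy)phenyl | O=C1O[C@H](O[C@H]3C[C@@H](C)CC[C@@H]3C(C)C)[C@@H]2[C@H]1C[C@@]2(O[Si](CC)(CC)CC)c1ccc(O[Si](C(C)C)(C(C)C)C(C)C)c(OC)c1 | intermediate
9 | sodium cis-3-aryl-2-formyl-3-(triethylsilyloxy)cyclobutane-1-carboxylate | [Na+].[O-]C(=O)[C@@H]1C[C@@](O[Si](CC)(CC)CC)(c2ccc(O[Si](C(C)C)(C(C)C)C(C)C)c(OC)c2)[C@@H]1C=O | intermediate (not isolated)
10 | sodium cis-3-aryl-2-(hydroxymethyl)-3-(triethylsilyloxy)cyclobutane-1-carboxylate | [Na+].[O-]C(=O)[C@@H]1C[C@@](O[Si](CC)(CC)CC)(c2ccc(O[Si](C(C)C)(C(C)C)C(C)C)c(OC)c2)[C@@H]1CO | intermediate (not isolated)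
11 | (1R,5S,6S)-6-[3-methoxy-4-(triisopropylsilyloxy)phenyl]-6-(triethylsilyloxy)-3-oxabicyclo[3.2.0]heptan-2-one | O=C1OC[C@@H]2[C@H]1C[C@@]2(O[Si](CC)(CC)CC)c1ccc(O[Si](C(C)C)(C(C)C)C(C)C)c(OC)c1 | intermediate
12 | (1R,5S,6S)-6-hydroxy-6-[3-methoxy-4-(triisopropylsilyloxy)phenyl]-3-oxabicyclo[3.2.0]heptan-2-one | O=C1OC[C@@H]2[C@H]1C[C@@]2(O)c1ccc(O[Si](C(C)C)(C(C)C)C(C)C)c(OC)c1 | intermediate
13 | 4-bromo-2-methoxyphenol | COc1cc(Br)ccc1O | starting material
14 | 1-(allyloxy)-4-bromo-2-methoxybenzene | C=CCOc1ccc(Br)cc1OC | intermediate
15 | 2-allyl-4-bromo-6-methoxyphenol | C=CCc1cc(Br)cc(OC)c1O | intermediate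
16 | 1-allyl-5-bromo-3-methoxy-2-(methoxymethoxy)benzene | C=CCc1cc(Br)cc(OC)c1OCOC | intermediate
17 | 3-[5-bromo-3-methoxy-2-(methoxymethoxy)phenyl]propane-1,2-diol (racemic) | OCC(O)Cc1cc(Br)cc(OC)c1OCOC | intermediate (not isolated)
18 | 2-[5-bromo-3-methoxy-2-(methoxymethoxy)phenyl]acetaldehyde | O=CCc1cc(Br)cc(OC)c1OCOC | intermediate
19 | 2-[5-bromo-3-methoxy-2-(methoxymethoxy)phenyl]acetic acid | OC(=O)Cc1cc(Br)cc(OC)c1OCOC | intermediate
20 | (S)-4-benzyl-2-oxazolidinone | O=C1OC[C@H](Cc2ccccc2)N1 | starting material
21 | mixed anhydride of 19 with pivalic acid | CC(C)(C)C(=O)OC(=O)Cc1cc(Br)cc(OC)c1OCOC | intermediate (not isolated)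
22 | (S)-4-benzyl-3-{2-[5-bromo-3-methoxy-2-(methoxymethoxy)phenyl]acetyl}oxazolidin-2-one | O=C(Cc1cc(Br)cc(OC)c1OCOC)N1C(=O)OC[C@@H]1Cc1ccccc1 | intermediate
23 | vanillin | COc1cc(C=O)ccc1O | starting material
24 | 3-methoxy-4-(methoxymethoxy)benzaldehyde | COCOc1ccc(C=O)cc1OC | intermediate
25 | (Z)-dibutylboron enolate of 22 | CCCCB(CCCC)O/C(=C\c1cc(Br)cc(OC)c1OCOC)N1C(=O)OC[C@@H]1Cc1ccccc1 | intermediate (not isolated)
26 | dibutylboron aldolate of 27 | O=C(N1C(=O)OC[C@@H]1Cc1ccccc1)[C@@H](c1cc(Br)cc(OC)c1OCOC)[C@H](OB(CCCC)CCCC)c1ccc(OCOC)c(OC)c1 | intermediate (not isolated)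
27 | (S)-4-benzyl-3-{(2S,3S)-2-[5-bromo-3-methoxy-2-(methoxymethoxy)phenyl]-3-hydroxy-3-[3-methoxy-4-(methoxymethoxy)phenyl]propanoyl}oxazolidin-2-one | O=C(N1C(=O)OC[C@@H]1Cc1ccccc1)[C@@H](c1cc(Br)cc(OC)c1OCOC)[C@H](O)c1ccc(OCOC)c(OC)c1 | intermediate
28 | (1S,2R)-2-[5-bromo-3-methoxy-2-(methoxymethoxy)phenyl]-1-[3-methoxy-4-(methoxymethoxy)phenyl]propane-1,3-diol | OC[C@@H](c1cc(Br)cc(OC)c1OCOC)[C@H](O)c1ccc(OCOC)c(OC)c1 | intermediate
29 | (1S,2R)-2-(5-bromo-2-hydroxy-3-methoxyphenyl)-1-(4-hydroxy-3-methoxyphenyl)propane-1,3-diol | OC[C@@H](c1cc(Br)cc(OC)c1O)[C@H](O)c1ccc(O)c(OC)c1 | intermediate (not isolated)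
30 | 4-[(R)-2-(5-bromo-2-hydroxy-3-methoxyphenyl)-3-hydroxypropylidene]-2-methoxycyclohexa-2,5-dien-1-one (quinone methide) | OC[C@@H](c1cc(Br)cc(OC)c1O)C=C1C=CC(=O)C(OC)=C1 | intermediate (not isolated)
31 | (2S,3R)-5-bromo-2-(4-hydroxy-3-methoxyphenyl)-3-(hydroxymethyl)-7-methoxy-2,3-dihydrobenzofuran | COc1cc([C@H]2Oc3c(OC)cc(Br)cc3[C@@H]2CO)ccc1O | intermediate
32 | (2S,3R)-5-bromo-3-[(tert-butyldimethylsilyloxy)methyl]-2-[4-(tert-butyldimethylsilyloxy)-3-methoxyphenyl]-7-methoxy-2,3-dihydrobenzofuran | COc1cc([C@H]2Oc3c(OC)cc(Br)cc3[C@@H]2CO[Si](C)(C)C(C)(C)C)ccc1O[Si](C)(C)C(C)(C)C | intermediate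
33 | (3R,4S) cis keto lactone (name as in step 19) | O=C1OC[C@@H](C(=O)c2ccc(O[Si](C(C)C)(C(C)C)C(C)C)c(OC)c2)[C@H]1Cc1cc(OC)c2O[C@H](c3ccc(O[Si](C)(C)C(C)(C)C)c(OC)c3)[C@@H](CO[Si](C)(C)C(C)(C)C)c2c1 | intermediate
34 | (3R,4R) trans keto lactone (name as in step 20) | O=C1OC[C@H](C(=O)c2ccc(O[Si](C(C)C)(C(C)C)C(C)C)c(OC)c2)[C@H]1Cc1cc(OC)c2O[C@H](c3ccc(O[Si](C)(C)C(C)(C)C)c(OC)c3)[C@@H](CO[Si](C)(C)C(C)(C)C)c2c1 | intermediate
35 | (3R,4R,7R) tris-silyl ether of the target (name as in step 21) | O=C1OC[C@H]([C@@H](O)c2ccc(O[Si](C(C)C)(C(C)C)C(C)C)c(OC)c2)[C@H]1Cc1cc(OC)c2O[C@H](c3ccc(O[Si](C)(C)C(C)(C)C)c(OC)c3)[C@@H](CO[Si](C)(C)C(C)(C)C)c2c1 | intermediate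
36 | CNP0233460.1, (3R,4R)-4-[(R)-hydroxy(4-hydroxy-3-methoxyphenyl)methyl]-3-{[(2S,3R)-2-(4-hydroxy-3-methoxyphenyl)-3-(hydroxymethyl)-7-methoxy-2,3-dihydrobenzofuran-5-yl]methyl}dihydrofuran-2(3H)-one | COc1cc([C@H]2Oc3c(OC)cc(C[C@H]4C(=O)OC[C@@H]4[C@@H](O)c4ccc(O)c(OC)c4)cc3[C@@H]2CO)ccc1O | target

## Step count and least certain steps

Total: 22 steps. Longest linear sequence: 14 steps (13 → 36 through steps 8–13 and 15–22). The cyclobutanol branch is 9 steps from 1 or from 5 to 36.

Step 5 (key step). The aryl-conjugated enol ether 7 has the lowest triplet energy in the flask, so sensitiser and furanone triplets may be quenched by energy transfer faster than they add. Conversion would then be slow, and side processes could gain ground: oxetane formation between excited acetone and the enol ether; electron transfer followed by loss of the silyl group and Michael-type coupling; and head-to-head addition through the alkene-centred triplet. Facial selectivity of menthyloxyfuranones in photocycloadditions is also incomplete, which would cost material at the purification of 8. The fallback sets out from 4 (and from 13 for the aryl group) and comes back at 12. 4 is irradiated at 254 nm in acetonitrile with 1,1-diethoxyethene, an alkene that neither absorbs nor quenches. This should give the head-to-tail adduct, cis-fused 6,6-diethoxy-4-[(1S,2R,5S)-menthyloxy]-3-oxabicyclo[3.2.0]heptan-2-one F1. Basic borohydride as in step 6, followed by aqueous HCl, should remove the auxiliary, relactonise and unmask the ketone to (1R,5S)-3-oxabicyclo[3.2.0]heptane-2,6-dione F2. 13 is silylated to 4-bromo-2-methoxy-1-(triisopropylsilyloxy)benzene F3, which is lithiated (n-BuLi), transmetalated with CeCl3 and added to the strained ketone of F2 at −78 °C from the convex face. This should give 12, at the cost of two more steps.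

Step 19. The primary alkylpalladium may undergo β-hydride elimination (towards the α-methylene lactone and the reduced arene) before it reductively eliminates. β-Carbon elimination may also cleave the ring-fusion bond in place of the CH2 bond, and the hindered tertiary alkoxide may exchange slowly onto palladium. The fallback gives up the cyclobutanol for this bond; it sets out from 2, 23 and 32 and comes back at 34. 2 is acetalised with (−)-menthol and crystallised to (5R)-5-[(1R,2S,5R)-menthyloxy]-2(5H)-furanone F4. 23 is silylated to 3-methoxy-4-(triisopropylsilyloxy)benzaldehyde F5 and converted with propane-1,3-dithiol into 2-[3-methoxy-4-(triisopropylsilyloxy)phenyl]-1,3-dithiane F6. 32 is lithiated and treated with paraformaldehyde to give the 5-(hydroxymethyl) compound F7, and bromination (CBr4, PPh3) gives the 5-(bromomethyl) compound F8. Lithiated F6 adds to F4 anti to the menthyloxy group, and the enolate is alkylated by F8 anti to the new substituent. This should give the all-trans 3-(arylmethyl)-4-(2-aryl-1,3-dithian-2-yl)-5-menthyloxy lactone F9. Basic borohydride and acid convert the acylal into the lactone, trans-3-(arylmethyl)-4-(2-aryl-1,3-dithian-2-yl)dihydrofuran-2(3H)-one F10, and dithiane cleavage (MeI, CaCO3, aqueous MeCN) gives 34.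

Step 6. The cyclobutane carbaldehyde may epimerise at its α-carbon before it is reduced; the resulting trans hydroxy acid cannot lactonise. Hydroxide may also remove the TES group, after which retro-aldol opening of the four-membered ring would follow. The fallback sets out from 8 and comes back at 11. LiAlH4 reduces both the lactone carbonyl and the masked aldehyde without a free aldehyde stage, giving cis-3-aryl-3-(triethylsilyloxy)cyclobutane-1,2-dimethanol F11. Oxidative lactonisation with TEMPO and PhI(OAc)2 should then start at the less hindered carbinol, the one remote from the quaternary carbon, and place the carbonyl where 11 has it.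

Step 21. This is a case of double diastereodifferentiation: a Felkin–Anh analysis of 34 (largest α-substituent C3) suggests that the inherent bias of C4 may oppose the catalyst, so facial selectivity may be poor. The fallback sets out from 34 and comes back at 35. Substrate-controlled reduction (L-Selectride, −78 °C) is used deliberately to give the (7S) epimer of 35, F12. Mitsunobu reaction with chloroacetic acid (PPh3, DIAD) inverts C7 to the (7R) chloroacetate of 35, F13. Thiourea and NaHCO3 in ethanol remove the chloroacetyl group without opening the lactone and give 35.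

## Further compounds

F1 | step 5 | cis-fused 6,6-diethoxy-4-[(1S,2R,5S)-menthyloxy]-3-oxabicyclo[3.2.0]heptan-2-one (menthyloxy anti to the cyclobutane) | O=C1O[C@H](O[C@H]3C[C@@H](C)CC[C@@H]3C(C)C)[C@@H]2[C@H]1CC2(OCC)OCC
F2 | step 5 | (1R,5S)-3-oxabicyclo[3.2.0]heptane-2,6-dione | O=C1OC[C@@H]2[C@H]1CC2=O
F3 | step 5 | 4-bromo-2-methoxy-1-(triisopropylsilyloxy)benzene | COc1cc(Br)ccc1O[Si](C(C)C)(C(C)C)C(C)C
F4 | step 19 | (5R)-5-[(1R,2S,5R)-menthyloxy]-2(5H)-furanone | O=C1C=C[C@H](O[C@@H]2C[C@H](C)CC[C@H]2C(C)C)O1
F5 | step 19 | 3-methoxy-4-(triisopropylsilyloxy)benzaldehyde | COc1cc(C=O)ccc1O[Si](C(C)C)(C(C)C)C(C)C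
F6 | step 19 | 2-[3-methoxy-4-(triisopropylsilyloxy)phenyl]-1,3-dithiane | COc1cc(C2SCCCS2)ccc1O[Si](C(C)C)(C(C)C)C(C)C
F7 | step 19 | [(2S,3R)-3-[(tert-butyldimethylsilyloxy)methyl]-2-[4-(tert-butyldimethylsilyloxy)-3-methoxyphenyl]-7-methoxy-2,3-dihydrobenzofuran-5-yl]methanol | COc1cc([C@H]2Oc3c(OC)cc(CO)cc3[C@@H]2CO[Si](C)(C)C(C)(C)C)ccc1O[Si](C)(C)C(C)(C)C
F8 | step 19 | (2S,3R)-5-(bromomethyl)-3-[(tert-butyldimethylsilyloxy)methyl]-2-[4-(tert-butyldimethylsilyloxy)-3-methoxyphenyl]-7-methoxy-2,3-dihydrobenzofuran | COc1cc([C@H]2Oc3c(OC)cc(CBr)cc3[C@@H]2CO[Si](C)(C)C(C)(C)C)ccc1O[Si](C)(C)C(C)(C)C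
F9 | step 19 | all-trans 3-(arylmethyl)-4-{2-[3-methoxy-4-(triisopropylsilyloxy)phenyl]-1,3-dithian-2-yl}-5-[(1R,2S,5R)-menthyloxy]dihydrofuran-2(3H)-one (arylmethyl as in 34) | O=C1O[C@@H](O[C@@H]2C[C@H](C)CC[C@H]2C(C)C)[C@H](C2(c3ccc(O[Si](C(C)C)(C(C)C)C(C)C)c(OC)c3)SCCCS2)[C@H]1Cc1cc(OC)c2O[C@H](c3ccc(O[Si](C)(C)C(C)(C)C)c(OC)c3)[C@@H](CO[Si](C)(C)C(C)(C)C)c2c1
F10 | step 19 | trans-3-(arylmethyl)-4-{2-[3-methoxy-4-(triisopropylsilyloxy)phenyl]-1,3-dithian-2-yl}dihydrofuran-2(3H)-one (arylmethyl as in 34) | O=C1OC[C@H](C2(c3ccc(O[Si](C(C)C)(C(C)C)C(C)C)c(OC)c3)SCCCS2)[C@H]1Cc1cc(OC)c2O[C@H](c3ccc(O[Si](C)(C)C(C)(C)C)c(OC)c3)[C@@H](CO[Si](C)(C)C(C)(C)C)c2c1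
F11 | step 6 | cis-3-[3-methoxy-4-(triisopropylsilyloxy)phenyl]-3-(triethylsilyloxy)cyclobutane-1,2-dimethanol | OC[C@@H]1C[C@@](O[Si](CC)(CC)CC)(c2ccc(O[Si](C(C)C)(C(C)C)C(C)C)c(OC)c2)[C@@H]1CO
F12 | step 21 | (7S) epimer of 35 | O=C1OC[C@H]([C@H](O)c2ccc(O[Si](C(C)C)(C(C)C)C(C)C)c(OC)c2)[C@H]1Cc1cc(OC)c2O[C@H](c3ccc(O[Si](C)(C)C(C)(C)C)c(OC)c3)[C@@H](CO[Si](C)(C)C(C)(C)C)c2c1
F13 | step 21 | (7R) chloroacetate of 35 | O=C1OC[C@H]([C@@H](OC(=O)CCl)c2ccc(O[Si](C(C)C)(C(C)C)C(C)C)c(OC)c2)[C@H]1Cc1cc(OC)c2O[C@H](c3ccc(O[Si](C)(C)C(C)(C)C)c(OC)c3)[C@@H](CO[Si](C)(C)C(C)(C)C)c2c1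
A1 | alternative 1 | (2S,3R)-5-bromo-2-(4-hydroxy-3-methoxyphenyl)-3-(hydroxymethyl)-7-methoxy-2,3-dihydrobenzofuran | COc1cc([C@H]2Oc3c(OC)cc(Br)cc3[C@@H]2CO)ccc1O
A2 | alternative 2 | (4R)-4-[(R)-[3-methoxy-4-(tert-butyldimethylsilyloxy)phenyl](tert-butyldimethylsilyloxy)methyl]dihydrofuran-2(3H)-one | O=C1OC[C@H]([C@@H](O[Si](C)(C)C(C)(C)C)c2ccc(O[Si](C)(C)C(C)(C)C)c(OC)c2)C1
A3 | alternative 2 | 3-[(R)-[3-methoxy-4-(tert-butyldimethylsilyloxy)phenyl](tert-butyldimethylsilyloxy)methyl]cyclobutan-1-one | O=C1CC(C1)[C@@H](O[Si](C)(C)C(C)(C)C)c1ccc(O[Si](C)(C)C(C)(C)C)c(OC)c1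
A4 | alternative 3 | (3R,4R)-trans-4-aroyl-3-(arylmethyl)dihydrofuran-2(3H)-one, all-TBS analogue of 34 | COc1cc([C@H]2Oc3c(OC)cc(C[C@H]4C(=O)OC[C@@H]4C(=O)c4ccc(O[Si](C)(C)C(C)(C)C)c(OC)c4)cc3[C@@H]2CO[Si](C)(C)C(C)(C)C)ccc1O[Si](C)(C)C(C)(C)C
A5 | alternative 3 | methyl (R)-2-(arylmethyl)-4-[3-methoxy-4-(tert-butyldimethylsilyloxy)phenyl]-4-oxobutanoate (arylmethyl as in A4) | COC(=O)[C@H](Cc1cc(OC)c2O[C@H](c3ccc(O[Si](C)(C)C(C)(C)C)c(OC)c3)[C@@H](CO[Si](C)(C)C(C)(C)C)c2c1)CC(=O)c1ccc(O[Si](C)(C)C(C)(C)C)c(OC)c1
A6 | alternative 3 | formaldehyde | C=O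
A7 | alternative 2 | (2S,3R)-5-(bromomethyl)-3-[(tert-butyldimethylsilyloxy)methyl]-2-[4-(tert-butyldimethylsilyloxy)-3-methoxyphenyl]-7-methoxy-2,3-dihydrobenzofuran | COc1cc([C@H]2Oc3c(OC)cc(CBr)cc3[C@@H]2CO[Si](C)(C)C(C)(C)C)ccc1O[Si](C)(C)C(C)(C)C
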